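Decide first what to carry from the two earlier runs: one number, the plateau ratio, the late amount of product divided by the late amount of intermediate B.

| flask | substrate | remark | time |
|---|---|---|---|
| Monday's | 6.7 mM | run made earlier |  |
| Thursday's | 15 mM | run made earlier |  |
| flask | 10 mM |  | 30 min |

| run | time / min | substrate / % | product / % | intermediate B / % |
|---|---|---|---|---|
| Monday's | 1.00 | 5.4 | 59.1 | 18.0 |
| Monday's | 3.00 | 0.5 | 94.6 | 4.0 |
| Monday's | 5.00 | 1.5 | 95.0 | 4.4 |
| Monday's | 8.00 | 0 | 95.8 | 4.3 |
| Monday's | 10.0 | 0 | 94.5 | 5.1 |
| Monday's | 15.0 | 1.0 | 95.1 | 3.2 |
| Monday's | 20.0 | 0 | 95.9 | 6.1 |
| Thursday's | 1.33 | 2.6 | 71.6 | 13.5 |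
| Thursday's | 2.00 | 1.4 | 86.5 | 8.5 |
| Thursday's | 3.00 | 0 | 90.4 | 6.3 |
| Thursday's | 5.00 | 0 | 97.5 | 4.5 |
| Thursday's | 8.00 | 0 | 96.4 | 3.4 |
| Thursday's | 12.0 | 0 | 93.9 | 5.2 |
| Thursday's | 20.0 | 0 | 93.8 | 5.7 |

(standard deviation of a reading: 1 percentage point)

- the analysis behind the earlier runs scatters by 1 percentage point, standard deviation
- steps under discussion: intermediate A -> intermediate B; substrate <-> intermediate A; intermediate B <-> product
- the reaction counts as stopped when no species that holds the substrate changes by six tenths of a point or more over the second half of the time

- why nothing more happens at 30 min, or that something still does (it is still moving / forward and back rates have come level / all of the substrate has reacted)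
- how much of the substrate has reacted by 30 min
- how much product there is at 30 min, in percent of the substrate charged
- how much intermediate B there is at 30 min, in percent of the substrate charged

The steps under discussion are substrate ⇌ intermediate A, intermediate A → intermediate B and intermediate B ⇌ product. Measure against an even split, a ratio of 1, as the zero of the scale. From 5.00 min onward, both runs hold far more product than intermediate B.

Do not trust one reading, though. On Monday's run, a single ratio swings from 15.7 to 29.7, and each reading of intermediate B carries a scatter of 1 percentage point. So pool the 9 readings from 5.00 min onward, summing product and summing intermediate B. This gives the plateau ratio, 20.5, read here as an apparent equilibrium constant.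

Next, object that the charge may shift it. Pooled separately, Monday's run gives 20.6 and Thursday's run 20.3, with a charge about twice as large, and this flask's 10 mM lies between them.

Then object that 30 min lies beyond the last reading. Product on Monday's run moves 0.9 points between 5.00 min and 20.0 min, inside the scatter, and substrate stays at or below 1.5% over those times. So commit, for this flask, to complete conversion, product 95.3% and intermediate B 4.66%.

The forecast says 100% reacted, product 95.3% and intermediate B 4.7%, and my figures round to these. It names the end as "forward and back rates have come level", and it takes the ratio over to this flask, holding that “A first-order equilibrium ratio does not depend on concentration”.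

The flask gives 100% reacted, product 95.5% and intermediate B 4.55%, and its end counts as "all of the substrate has reacted", where the forecast said otherwise.

    intermediate A → intermediate B (k = 0.0370 s⁻¹)
    substrate ⇌ intermediate A (K = 2.70, k = 0.210 s⁻¹)
    intermediate B ⇌ product (K = 21.0, k = 0.0540 s⁻¹)

Substrate stands at 0% at 15.0 min, and no share moves over the second half of the time, 0 points. The plateau ratio 20.5 puts intermediate B at 4.66% in this flask, against 4.55%. Carried to the same flask read at 80 min, the plateau ratio again gives 4.66%, and that flask holds intermediate B at 4.55%.

The data are simulated with constants of no real substance.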